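Each ring (ring A = ring B) is numbered C1 (benzylic CH2), C2 and C3 (Br), C4 and C5 (OH), C6 (H). The enabling feature is that the adjacent carbons C2 and C3 of both benzene rings hold the same atom, bromine, with C3 next to the C4 oxygen. A C2≡C3 aryne can accept both halogens, and either direction of addition ends in one product.
Cuts, in retrosynthetic order: the four ketal C–O bonds masking the two catechols; the four C–Br bonds (C2–Br and C3–Br in ring A and ring B), back to a bis(2-trimethylsilyl-3-triflyloxy) ether; the C3–O sulfonyl and C2–Si bonds; one benzylic C–O bond of the central ether; the ester oxidation level at C1.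
Forward: both benzene rings are bought intact in methyl gallate, whose third oxygen becomes the C3 leaving group, and the only ring made is the dioxole ketal (step 1). C2 is silylated on the monomer, so butyllithium never meets a dibenzyl ether prone to [1,2]-Wittig rearrangement. Two monomers are joined through oxygen in step 6, the bromines enter in step 8 and the ketals leave in step 9.
Stereochemistry: the target is achiral, without stereocentres or configured double bonds, so nothing has to be set or preserved.

Key step: step 8

Remark: ring positions are cited with the C1–C6 numbering above, also for the benzodioxole intermediates. Reagents without a number are taken to be commercial.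

Step 1
Reactants: 1 methyl gallate; 2 2,2-dimethoxypropane
Product: 3 methyl 7-hydroxy-2,2-dimethyl-1,3-benzodioxole-5-carboxylate
Conditions: 2 (3 equiv), p-TsOH·H2O (cat.), toluene, reflux, MeOH removed over 4 Å sieves
Reagents that add atoms: 2,2-dimethoxypropane (2), COC(C)(C)OC
Why: Acid-catalysed transketalisation; only two neighbouring phenols can bridge the isopropylidene carbon, and the two adjacent pairs of the symmetric gallate are equivalent, so one five-membered catechol ketal should form and leave a single phenol (the future C3 oxygen) free.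

Step 2
Reactants: 3 methyl 7-hydroxy-2,2-dimethyl-1,3-benzodioxole-5-carboxylate; 4 isopropyl isocyanate
Product: 5 methyl 2,2-dimethyl-7-[(isopropylcarbamoyl)oxy]-1,3-benzodioxole-5-carboxylate
Conditions: 4 (1.3 equiv), Et3N (0.2 equiv), CH2Cl2, rt
Reagents that add atoms: isopropyl isocyanate (4), CC(C)N=C=O
Why: Amine-catalysed addition of a phenol to an isocyanate (carbamoylation) installs the N-isopropyl carbamate, a strong ortho-directing group that can later be removed with mild base.

Step 3
Reactants: 5 methyl 2,2-dimethyl-7-[(isopropylcarbamoyl)oxy]-1,3-benzodioxole-5-carboxylate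
Product: 6 6-(hydroxymethyl)-2,2-dimethyl-1,3-benzodioxol-4-yl N-isopropylcarbamate
Conditions: i-Bu2AlH (3.5 equiv), CH2Cl2, −78 °C; aq. potassium sodium tartrate
Reagents that add atoms: none
Why: Ester reduction with i-Bu2AlH; the first equivalent removes the carbamate N–H and the resulting aluminium-bound carbamate anion resists hydride, so at low temperature only the methyl ester should be reduced to the benzylic alcohol, whereas LiAlH4 would strip the aryl carbamate.

Step 4
Reactants: 6 6-(hydroxymethyl)-2,2-dimethyl-1,3-benzodioxol-4-yl N-isopropylcarbamate; 7 chlorotrimethylsilane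
Product: 11 6-(hydroxymethyl)-2,2-dimethyl-5-(trimethylsilyl)-1,3-benzodioxol-4-yl N-isopropylcarbamate, via N,O-bis(trimethylsilyl) derivative 8 (not isolated), via C2-aryllithium 9 (not isolated), via tris(trimethylsilyl) compound 10 (not isolated)
Conditions: TMSOTf (2.3 equiv), TMEDA, Et2O, 0 °C to rt; n-BuLi (2 equiv), TMEDA, −78 °C; 7, −78 °C to rt; aq. NaHSO4
Reagents that add atoms: chlorotrimethylsilane (7), C[Si](C)(C)Cl; trimethylsilyl trifluoromethanesulfonate, C[Si](C)(C)OS(=O)(=O)C(F)(F)F (its silyl groups stand only in 8–10 and are lost on work-up)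
Why: Directed ortho-metalation; TMSOTf/TMEDA masks N–H and O–H in the flask, the N-silyl carbamate guides n-BuLi to C2, its only free ortho position (C4 is oxygenated) and one also flanked by the benzylic oxygen, the weaker dioxole director at C6 cannot compete, and quenching with 7 (or an O-to-C silyl shift in 9, which gives the same C2 silane) followed by mild acid work-up that strips only the N- and O-silyl groups should give 11.

Step 5
Reactants: 11 6-(hydroxymethyl)-2,2-dimethyl-5-(trimethylsilyl)-1,3-benzodioxol-4-yl N-isopropylcarbamate (half of the material)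
Product: 12 6-(bromomethyl)-2,2-dimethyl-5-(trimethylsilyl)-1,3-benzodioxol-4-yl N-isopropylcarbamate
Conditions: CBr4, PPh3, CH2Cl2, 0 °C
Reagents that add atoms: carbon tetrabromide, BrC(Br)(Br)Br
Why: Appel reaction; the alcohol is activated as an alkoxyphosphonium salt and displaced by bromide under essentially neutral conditions, avoiding the HBr that could protodesilylate C2 or open the ketal, and the labile bromide is used without storage.

Step 6
Reactants: 11 6-(hydroxymethyl)-2,2-dimethyl-5-(trimethylsilyl)-1,3-benzodioxol-4-yl N-isopropylcarbamate; 12 6-(bromomethyl)-2,2-dimethyl-5-(trimethylsilyl)-1,3-benzodioxol-4-yl N-isopropylcarbamate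
Product: 13 bis{[7-(isopropylcarbamoyloxy)-2,2-dimethyl-6-(trimethylsilyl)-1,3-benzodioxol-5-yl]methyl} ether
Conditions: Ag2O (1.5 equiv), 4 Å MS, CH2Cl2, rt, dark
Reagents that add atoms: none
Why: Silver-oxide-promoted Williamson etherification; Ag2O pulls bromide from a benzylic carbon whose ionisation is helped by the para C4 oxygen and the neutral primary alcohol 11 captures it, so no alkoxide is present that could trigger E1cB loss of the N–H carbamate or attack the neighbouring silicon.

Step 7
Reactants: 13 bis{[7-(isopropylcarbamoyloxy)-2,2-dimethyl-6-(trimethylsilyl)-1,3-benzodioxol-5-yl]methyl} ether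
Product: 15 bis{[2,2-dimethyl-6-(trimethylsilyl)-7-(trifluoromethanesulfonyloxy)-1,3-benzodioxol-5-yl]methyl} ether, via bis(phenol) 14 (not isolated)
Conditions: DBU, Et2NH, MeCN, 40 °C; then PhNTf2, rt
Reagents that add atoms: N-phenylbis(trifluoromethanesulfonimide), O=S(=O)(N(c1ccccc1)S(=O)(=O)C(F)(F)F)C(F)(F)F
Why: DBU removes each carbamate N–H and the anion expels the phenoxide by E1cB elimination, Et2NH scavenges the isocyanate as a urea, and the hindered phenoxides of 14 are triflated in the same pot by the mild donor PhNTf2, the established carbamate-to-triflate exchange for ortho-silylaryl triflates, which leaves ketal, ether and C–Si bonds untouched.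

Step 8
Reactants: 15 bis{[2,2-dimethyl-6-(trimethylsilyl)-7-(trifluoromethanesulfonyloxy)-1,3-benzodioxol-5-yl]methyl} ether; 16 1,2-dibromo-1,1,2,2-tetrachloroethane
Product: 20 bis[(6,7-dibromo-2,2-dimethyl-1,3-benzodioxol-5-yl)methyl] ether, via ring-A aryne 17 (not isolated), via half-brominated silyl triflate 18 (not isolated), via ring-B aryne 19 (not isolated)
Conditions: KF (6 equiv), 18-crown-6 (6 equiv), KBr (4 equiv), 16 (6 equiv), THF, 0 °C to rt, dark
Reagents that add atoms: 1,2-dibromo-1,1,2,2-tetrachloroethane (16), BrC(Cl)(Cl)C(Cl)(Cl)Br; potassium bromide, [K+].[Br-] (bromide carrier, regenerated from 16)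
Why: Fluoride attacks the C2 silicon and triflate leaves from C3, so ring A and then ring B pass through a C2≡C3 aryne (17, 19); bromide adds to the strained triple bond and the ortho-bromoaryl anion abstracts Br+ from 16 by halophilic attack, after which the remaining Cl2C(−)–CCl2Br fragment collapses to Cl2C=CCl2 and bromide, which re-enters the cycle. The closest known reaction type is the vicinal dihalogenation of arynes released from ortho-silylaryl triflates, by insertion into a halogen–halogen bond or by three-component capture with a halide and a halogen-atom donor; here it must run once in each ring and forms four C–Br bonds. No ring is closed and no stereocentre is created. The inductive pull of the C4 oxygen steers bromide to C2 and puts the charge on C3, yet this regiochemistry is immaterial, because the reverse addition, loss of bromide from the anion (which only regenerates the aryne) and bromine exchange between anion and product all converge on the same 2,3-dibromide. The selectivity that matters is chemoselectivity: aryne capture must beat electrophilic bromination at C6–H and ipso-bromodesilylation at C2, which is secured by the absence of free Br2 (16 hands bromine only to carbanions) and by the deactivating triflate or bromines on every ring present. Protonation of the anion and cycloaddition of the aryne onto the tethered ring are held back by an ether solvent without acidic C–H, a high concentration of bromide and 16, and slow fluoride release from sparingly soluble KF, so that only one aryne is alive at a time.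

Step 9
Reactants: 20 bis[(6,7-dibromo-2,2-dimethyl-1,3-benzodioxol-5-yl)methyl] ether
Product: 21 bis(2,3-dibromo-4,5-dihydroxybenzyl) ether
Conditions: TFA–CH2Cl2–H2O (10:10:1), 0 °C, argon, short contact; evaporation with toluene
Reagents that add atoms: none
Why: Acid-catalysed ketal hydrolysis; opening of the protonated dioxole gives a tertiary oxocarbenium ion far more readily than the central ether can ionise to a benzylic cation destabilised by the C2 and C3 bromines, so short cold contact in a medium free of alcohols should release both catechols and leave the C–O–C link intact.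

Compound list
1 | methyl gallate | COC(=O)c1cc(O)c(O)c(O)c1 | starting material
2 | 2,2-dimethoxypropane | COC(C)(C)OC | starting material
3 | methyl 7-hydroxy-2,2-dimethyl-1,3-benzodioxole-5-carboxylate | COC(=O)c1cc(O)c2OC(C)(C)Oc2c1 | intermediate
4 | isopropyl isocyanate | CC(C)N=C=O | starting material
5 | methyl 2,2-dimethyl-7-[(isopropylcarbamoyl)oxy]-1,3-benzodioxole-5-carboxylate | COC(=O)c1cc(OC(=O)NC(C)C)c2OC(C)(C)Oc2c1 | intermediate
6 | 6-(hydroxymethyl)-2,2-dimethyl-1,3-benzodioxol-4-yl N-isopropylcarbamate | OCc1cc(OC(=O)NC(C)C)c2OC(C)(C)Oc2c1 | intermediate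
7 | chlorotrimethylsilane | C[Si](C)(C)Cl | starting material
8 | 2,2-dimethyl-6-[(trimethylsilyloxy)methyl]-1,3-benzodioxol-4-yl N-isopropyl-N-(trimethylsilyl)carbamate | C[Si](C)(C)OCc1cc(OC(=O)N(C(C)C)[Si](C)(C)C)c2OC(C)(C)Oc2c1 | intermediate
9 | 5-lithio derivative of 8 (lithium at C2) | [Li]c1c(CO[Si](C)(C)C)cc2OC(C)(C)Oc2c1OC(=O)N(C(C)C)[Si](C)(C)C | intermediate
10 | 5-(trimethylsilyl) derivative of 8 (C-, N- and O-silylated) | C[Si](C)(C)OCc1cc2OC(C)(C)Oc2c(OC(=O)N(C(C)C)[Si](C)(C)C)c1[Si](C)(C)C | intermediate
11 | 6-(hydroxymethyl)-2,2-dimethyl-5-(trimethylsilyl)-1,3-benzodioxol-4-yl N-isopropylcarbamate | OCc1cc2OC(C)(C)Oc2c(OC(=O)NC(C)C)c1[Si](C)(C)C | intermediate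
12 | 6-(bromomethyl)-2,2-dimethyl-5-(trimethylsilyl)-1,3-benzodioxol-4-yl N-isopropylcarbamate | BrCc1cc2OC(C)(C)Oc2c(OC(=O)NC(C)C)c1[Si](C)(C)C | intermediate
13 | bis{[7-(isopropylcarbamoyloxy)-2,2-dimethyl-6-(trimethylsilyl)-1,3-benzodioxol-5-yl]methyl} ether | CC1(C)Oc2cc(COCc3cc4OC(C)(C)Oc4c(OC(=O)NC(C)C)c3[Si](C)(C)C)c([Si](C)(C)C)c(OC(=O)NC(C)C)c2O1 | intermediate
14 | bis{[7-hydroxy-2,2-dimethyl-6-(trimethylsilyl)-1,3-benzodioxol-5-yl]methyl} ether | CC1(C)Oc2cc(COCc3cc4OC(C)(C)Oc4c(O)c3[Si](C)(C)C)c([Si](C)(C)C)c(O)c2O1 | intermediate
15 | bis{[2,2-dimethyl-6-(trimethylsilyl)-7-(trifluoromethanesulfonyloxy)-1,3-benzodioxol-5-yl]methyl} ether | CC1(C)Oc2cc(COCc3cc4OC(C)(C)Oc4c(OS(=O)(=O)C(F)(F)F)c3[Si](C)(C)C)c([Si](C)(C)C)c(OS(=O)(=O)C(F)(F)F)c2O1 | intermediate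
16 | 1,2-dibromo-1,1,2,2-tetrachloroethane | BrC(Cl)(Cl)C(Cl)(Cl)Br | starting material
17 | mono-aryne: ring A is the 6,7-didehydro-2,2-dimethyl-1,3-benzodioxol-5-yl unit (C2≡C3), ring B still the silyl triflate | CC1(C)OC2=C(O1)C#CC(COCc3cc4OC(C)(C)Oc4c(OS(=O)(=O)C(F)(F)F)c3[Si](C)(C)C)=C2 | intermediate
18 | (6,7-dibromo-2,2-dimethyl-1,3-benzodioxol-5-yl)methyl [2,2-dimethyl-6-(trimethylsilyl)-7-(trifluoromethanesulfonyloxy)-1,3-benzodioxol-5-yl]methyl ether | CC1(C)Oc2cc(COCc3cc4OC(C)(C)Oc4c(OS(=O)(=O)C(F)(F)F)c3[Si](C)(C)C)c(Br)c(Br)c2O1 | intermediate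
19 | second aryne: ring B is the 6,7-didehydro unit (C2≡C3), ring A already the 2,3-dibromide | CC1(C)OC2=C(O1)C#CC(COCc3cc4OC(C)(C)Oc4c(Br)c3Br)=C2 | intermediate
20 | bis[(6,7-dibromo-2,2-dimethyl-1,3-benzodioxol-5-yl)methyl] ether | CC1(C)Oc2cc(COCc3cc4OC(C)(C)Oc4c(Br)c3Br)c(Br)c(Br)c2O1 | intermediate
21 | bis(2,3-dibromo-4,5-dihydroxybenzyl) ether | Oc1cc(COCc2cc(O)c(O)c(Br)c2Br)c(Br)c(Br)c1O | target

Total steps: 9. Longest linear sequence: 9 (1 → 3 → 5 → 6 → 11 → 12 → 13 → 15 → 20 → 21).

Steps most likely to fail

Step 8. Capture of the aryne may be incomplete. The bromoaryl anion may be protonated (net hydrobromination), fluoride or solvent may add to the triple bond, or the aryne may react with the tethered ring. Every such loss counts twice, because two arynes per molecule must be trapped cleanly. The fallback places the two bromines one after the other without an aryne and sets out from 15. Ipso-bromodesilylation at C2 with NBS in MeCN in the dark, where silicon marks the carbon that the electrophile enters, should give bis[(6-bromo-2,2-dimethyl-7-trifluoromethanesulfonyloxy-1,3-benzodioxol-5-yl)methyl] ether F1. The two C3 triflates are then exchanged for bromide with LiBr and catalytic [Cp*Ru(MeCN)3]OTf in 1,3-dimethyl-2-imidazolidinone at about 100 °C. This is a known aryl triflate-to-halide conversion through an η6-arene complex, and it tolerates aryl bromides. The sequence comes back to the route at 20.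

Step 9. The para C4 oxygen may assist ionisation of the benzylic C–O bond during ketal hydrolysis, so that the central ether is solvolysed along with the ketals. The fallback does not defend the ether but rebuilds it, and sets out from 20. Exhaustive solvolysis (aq. HCl, dioxane, heating) gives 2,3-dibromo-4,5-dihydroxybenzyl alcohol F2. F2 is then re-condensed at high concentration in a non-nucleophilic solvent (cat. p-TsOH, 4 Å sieves, nitromethane). The para-quinone methide derived from the C4 hydroxyl is captured by the benzylic hydroxyl of a second molecule, and removal of water drives the equilibrium. This is the self-etherification typical of para-hydroxybenzyl alcohols, and it comes back to the route at 21.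

Step 6. Substitution at a benzylic carbon next to SiMe3 may be slow, which would let hydrolysis of the bromide or N-alkylation of the carbamate compete. The fallback forms the C–O bond at an sp2 carbon instead and sets out from 11, omitting 12. Oxidation with MnO2 (CH2Cl2, rt) gives 6-formyl-2,2-dimethyl-5-(trimethylsilyl)-1,3-benzodioxol-4-yl N-isopropylcarbamate F3. Reductive homo-etherification with Et3SiH and catalytic BiBr3 in MeCN then joins two molecules. One aldehyde is hydrosilylated, its silyl ether adds to a second aldehyde, and the oxocarbenium ion is reduced. The sequence comes back to the route at 13.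

Further compounds
F1 | step 8 | bis[(6-bromo-2,2-dimethyl-7-trifluoromethanesulfonyloxy-1,3-benzodioxol-5-yl)methyl] ether | CC1(C)Oc2cc(COCc3cc4OC(C)(C)Oc4c(OS(=O)(=O)C(F)(F)F)c3Br)c(Br)c(OS(=O)(=O)C(F)(F)F)c2O1
F2 | step 9 | 2,3-dibromo-4,5-dihydroxybenzyl alcohol | OCc1cc(O)c(O)c(Br)c1Br
F3 | step 6 | 6-formyl-2,2-dimethyl-5-(trimethylsilyl)-1,3-benzodioxol-4-yl N-isopropylcarbamate | O=Cc1cc2OC(C)(C)Oc2c(OC(=O)NC(C)C)c1[Si](C)(C)C
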